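We decide to reckon this flask from its two ends and join them in one number.

- delta: substrate 20 mM; gas phase 12 mM (held); the very flask that is asked about, followed so far
- flask: substrate 20 mM; gas phase 12 mM (held); time 40 min

delta run (percent of the substrate charged): time / min: target / % = 2.50: 15; 5.00: 31; 6.00: 34; 10.0: 43; 12.0: 38; 15.0: 35

(readings scatter by 2 percentage points)

- the earlier runs were read with a standard deviation of 2 percentage points
- at the start none of the gas phase is in solution

- dusk: doubling the saturation concentration of gas phase, all else as stated
- winter: doubling the transfer coefficient of the gas phase, all else as stated

* amount of target at 40 min, in percent of the substrate charged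
* the change that raises the amount of target at 40 min, in percent of the substrate charged most ("none" if none brings more than 2 percentage points) (dusk / winter / none)
* amount of target at 40 min, in percent of the substrate charged, after dusk

At the early end we take target y to grow in proportion to time t, at s = 0.0600 min⁻¹ of the charge, as read from the first delta reading. At the late end we take it to fade exponentially. We take formation and loss as pseudo-first-order steps of like pace, so y/t falls exponentially and ln(y/t) is a straight line in t. Between the first and last readings, λ = 0.0756 min⁻¹, our fading rate, with a fading life 1/λ of 13.2 min.

The ladder has three rungs. We put the gas phase entering solution first: y/t reads 0.0600 min⁻¹ at the first delta reading and 0.0620 min⁻¹ at the second, so within the scatter no lag shows by 2.50 min, the shortest of our times. Next comes the fading life, over which target rises and turns in the delta readings. Longest is the asked time, 3.03 lives long, so by our reckoning this flask stands in the tail.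

Joining the ends, we commit to 14.1%; one standard deviation on the first reading moves this by about 3.8 percentage points. If dusk speeds both steps equally, the dusk flask at 40 min equals the undisturbed flask at 80.0 min, for which we reckon 1.37%, less than our 14.1%. Winter has no visible lag to remove, so we choose none.

The forecast says 3%, lower than our figure, with none as its choice of change and 0.5% after dusk: “More gas, by either change, only speeds the destruction, so neither helps.”

The flask gives 12.1%, with none as the best change and 2.62% after dusk; dusk moves target by −9.5 points, winter by −0.24 points.

    gas phase ⇌ dissolved gas, rate k1*(csat - [dissolved gas]) (kL = 3.75 min⁻¹)
    substrate + dissolved gas ⇌ target (K = 700 L mol⁻¹, k = 7.80 L mol⁻¹ min⁻¹)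
    dissolved gas + target → over-reacted product (k = 3.24 L mol⁻¹ min⁻¹)
    target → over-reaction product (k = 0.0432 min⁻¹)

At 40.0 min this flask has not come to rest: substrate 4.92% and target 12.1% remain, and target is made more slowly than it is used, each step taken net, at 0.326 of that rate. Ten times the asked time is 30.2 fading lives. By then target stands at 0% and substrate at 0%, while over-reacted product goes from 39.0% to 47.0% and over-reaction product from 44.0% to 53.0%.

For the neighbour flask read at 1.0 h, λ gives target at 4.67%. That flask holds 3.81% of target.

The data were computed with made-up constants, noise included.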